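**Plan**

Numbering as 3,4-dihydronaphthalene-2-carbaldehyde: ring B = C1 (vinyl CH), C2 (C–CHO), C3 (CH–CH2OAc), C4 (CH–aryl), C4a, C8a; ring A = C4a–C8a with 6-OH and 7-OMe.
Retrosynthesis: remove two phenol silyl groups, then cut ring B at C1–C8a and C4–C4a in one stroke. This frees ring A as a guaiacol metalated para to its oxygen and leaves the chain C4–C3–C2(CHO)=C1, which is then cut at C3–C4 (aldol).
Enabling feature: C8a is para to the 6-oxygen (Grignard site of 4-bromoguaiacol) and C4a is para to the 7-methoxyl (Friedel–Crafts site). C4 is benzylic and para to the oxygen of the pendant ring (latent quinone-methide cation), and C1=C2–CHO is a 2-substituted malondialdehyde with two interchangeable formyl carbons.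
The chain is therefore stored as a temporary ring, a 2-aryl-2,3-dihydrofuran-4-carbaldehyde, whose ring oxygen masks the C4 cation and one formyl group at once and ends up as the aldehyde oxygen.
Forward: an Evans aldol joins C3–C4; reduction, monoacetylation, alkene cleavage, dehydration and formylation build the dihydrofuran; ring A is then joined and ring B closed in one flask; desilylation ends the route.
Stereochemistry: C3 comes from the auxiliary-controlled aldol and is never touched again; C4 is erased on ionisation and reset trans to the C3 side chain in the ring closure.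

Key step: step 10

Assumption: the stereodescriptors of the SMILES are read as the trans (3R,4S) isomer; TBS = tert-butyldimethylsilyl and Ar = 4-(TBSO)-3-methoxyphenyl throughout.

**Route**

Step 1
Reactants: 1 vanillin (4-hydroxy-3-methoxybenzaldehyde)
Product: 2 4-(tert-butyldimethylsilyloxy)-3-methoxybenzaldehyde (ArCHO)
Conditions: TBSCl, imidazole, DMF, rt
Reagents that add atoms: tert-butyldimethylsilyl chloride, CC(C)(C)[Si](C)(C)Cl
Why: Imidazole-promoted silyl ether formation masks the acidic phenol for the boron aldol, hydride and Grignard steps and forms no stereocenter.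

Step 2
Reactants: 3 (S)-4-benzyloxazolidin-2-one; 4 pent-4-enoyl chloride
Product: 5 (S)-4-benzyl-3-(pent-4-enoyl)oxazolidin-2-one
Conditions: Et3N, DMAP (cat.), CH2Cl2, 0 °C → rt
Reagents that add atoms: none
Why: DMAP-catalysed N-acylation of the oxazolidinone by the acid chloride gives the imide for the aldol and leaves the auxiliary stereocenter untouched.

Step 3
Reactants: 5 (S)-4-benzyl-3-(pent-4-enoyl)oxazolidin-2-one; 2 ArCHO
Product: 8 (S)-4-benzyl-3-[(2S)-2-{(S)-hydroxy(Ar)methyl}pent-4-enoyl]oxazolidin-2-one (syn aldol), via Z-boron enolate 6 (not isolated), via boron aldolate 7 (not isolated)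
Conditions: Bu2BOTf, Et3N, CH2Cl2, –78 → 0 °C; 2, –78 → 0 °C; then pH 7 buffer, MeOH, aq. H2O2, 0 °C
Reagents that add atoms: none
Why: In the Evans syn-aldol the Z-boron enolate reacts through a closed chair transition state on the face away from the benzyl group, which sets the (S) center alpha to the imide (the future C3) and the (S) carbinol center.

Step 4
Reactants: 8 syn aldol imide
Product: 9 (1S,2R)-1-Ar-2-allylpropane-1,3-diol
Conditions: LiBH4, THF–Et2O, 0 °C; aqueous work-up
Reagents that add atoms: none
Why: Reductive cleavage of the imide by LiBH4 (hydride attack on the exocyclic carbonyl) frees the primary alcohol that becomes the acetoxymethyl group and returns the auxiliary, and neither stereocenter is disturbed.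

Step 5
Reactants: 9 (1S,2R)-1-Ar-2-allylpropane-1,3-diol
Product: 10 (2R)-2-[(S)-hydroxy(Ar)methyl]pent-4-en-1-yl acetate
Conditions: AcCl (1.05 equiv), 2,4,6-collidine, CH2Cl2, –78 °C
Reagents that add atoms: acetyl chloride, CC(=O)Cl
Why: Kinetically selective O-acylation at low temperature with a hindered pyridine base takes the unhindered primary hydroxyl in preference to the secondary benzylic one, and no stereocenter is affected.

Step 6
Reactants: 10 (2R)-2-[(S)-hydroxy(Ar)methyl]pent-4-en-1-yl acetate
Product: 13 [(2S,3R)-2-Ar-5-hydroxytetrahydrofuran-3-yl]methyl acetate (anomer mixture; Ar trans to CH2OAc), via vicinal diol 11 (not isolated), via hydroxy aldehyde 12 (not isolated)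
Conditions: OsO4 (cat.), NaIO4, 2,6-lutidine, dioxane–H2O, rt
Reagents that add atoms: osmium tetroxide, O=[Os](=O)(=O)=O; sodium periodate, [Na+].[O-]I(=O)(=O)=O
Why: Lemieux–Johnson cleavage (catalytic dihydroxylation then periodate glycol fission) removes the terminal CH2, and the aldehyde is trapped at once by the benzylic hydroxyl as the five-membered lactol, whose new anomeric center is lost again in step 7.

Step 7
Reactants: 13 lactol
Product: 15 [(2S,3R)-2-Ar-2,3-dihydrofuran-3-yl]methyl acetate, via anomeric mesylate 14 (not isolated)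
Conditions: MsCl, Et3N, CH2Cl2, –40 °C → reflux
Reagents that add atoms: none
Why: Mesylation of the lactol and amine-induced elimination of the anomeric sulfonate, the standard route from 2-deoxy lactols to furanoid glycals, gives the cyclic enol ether without touching C2 or C3 of the furan ring.

Step 8
Reactants: 15 dihydrofuran
Product: 17 [(2S,3R)-2-Ar-4-formyl-2,3-dihydrofuran-3-yl]methyl acetate, via iminium chloride 16 (not isolated)
Conditions: POCl3, DMF, 0 °C → rt; then aq. NaHCO3, 0 °C
Reagents that add atoms: N,N-dimethylformamide (formyl carbon), CN(C)C=O; water (formyl oxygen), O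
Why: Vilsmeier–Haack formylation of a cyclic enol ether at its nucleophilic beta carbon, as in the preparation of 2-C-formyl glycals, is far faster than attack on the silyloxyanisole ring and forms no stereocenter.

Step 9
Reactants: 18 4-bromo-2-methoxyphenol
Product: 19 (4-bromo-2-methoxyphenoxy)(tert-butyl)dimethylsilane (ArBr)
Conditions: TBSCl, imidazole, DMF, rt
Reagents that add atoms: tert-butyldimethylsilyl chloride, CC(C)(C)[Si](C)(C)Cl
Why: Silyl ether formation masks the phenol so that the bromide para to oxygen can be turned into a Grignard reagent.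

Step 10
Reactants: 19 ArBr; 17 [(2S,3R)-2-Ar-4-formyl-2,3-dihydrofuran-3-yl]methyl acetate
Product: 23 (3R,4S)-3-(acetoxymethyl)-4-Ar-6-(TBSO)-7-methoxy-3,4-dihydronaphthalene-2-carbaldehyde, via arylmagnesium bromide 20 (not isolated), via dihydrofuranyl carbinol 21 (not isolated), via benzylic cation 22 (not isolated)
Conditions: 19, Mg turnings, THF, 40 °C; added to 17, THF, –78 °C; then CH2Cl2, TFA (excess), –78 → 0 °C, same flask
Reagents that add atoms: none
Why: Proposed new method: arylmagnesium 20, whose metal sits para to the silyloxy group, adds to the formyl carbon of 17 (C1–C8a; the aldehyde reacts far faster than the primary acetate at –78 °C, a stray conjugate addition–elimination at the enol-ether carbon leads to the same enal because the two formyl carbons of the masked malondialdehyde are equivalent, and the benzylic ether at C4 is inert to base, so ring A can be joined only through C8a). On acidification carbinol 21 ionises to an aryl-, vinyl- and oxygen-stabilised cation that is an O-benzyl oxocarbenium ion, and heterolysis of its O–C4 bond releases the (E)-2-substituted cinnamaldehyde together with the para-silyloxybenzyl (quinone-methide-type) cation in 22, the former ring oxygen becoming the aldehyde oxygen. Ring B then closes by a 6-exo-trig Friedel–Crafts attack of C4a, the position para to the 7-methoxyl, on C4 (C4–C4a), the other ortho position being crowded between side chain and methoxyl. The closest known reaction types are the 1,2-addition of organometallics to beta-alkoxy- or beta-aminoacroleins with acidic transposition to enals (Stork–Danheiser type) and the TFA-induced cyclisation of alpha-hydroxybenzyl benzylidene precursors to trans-1-aryl-1,2-dihydronaphthalenes, and only their fusion through the dihydrofuran relay is new. The one new stereocenter, C4, is planar in 22 and is set by the untouched C3 center, since the pendant aryl group takes the face anti to the acetoxymethyl group in the half-chair transition state and gives the trans (3R,4S) product, while the carbinol center of 21 and the old C2 center of the furan are erased. The alkene geometry that closure needs is secured by acid-mediated equilibration of the push–pull enal toward the isomer with ring A cis to C3.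

Step 11
Reactants: 23 bis-silyl ether
Product: 24 (3R,4S)-3-(acetoxymethyl)-6-hydroxy-4-(4-hydroxy-3-methoxyphenyl)-7-methoxy-3,4-dihydronaphthalene-2-carbaldehyde (target)
Conditions: TBAF, AcOH, THF, 0 °C
Reagents that add atoms: none
Why: Fluoride cleavage of the two aryl silyl ethers, buffered with acetic acid so that the phenoxides cannot attack the primary acetate or trigger loss of acetic acid, leaves both stereocenters untouched.

**Compound list**

1 | vanillin | O=Cc1ccc(O)c(OC)c1 | starting material
2 | 4-(TBSO)-3-methoxybenzaldehyde | O=Cc1ccc(O[Si](C)(C)C(C)(C)C)c(OC)c1 | intermediate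
3 | (S)-4-benzyloxazolidin-2-one | O=C1OC[C@H](Cc2ccccc2)N1 | starting material
4 | pent-4-enoyl chloride | C=CCCC(=O)Cl | starting material
5 | (S)-4-benzyl-3-(pent-4-enoyl)oxazolidin-2-one | O=C1OC[C@H](Cc2ccccc2)N1C(=O)CCC=C | intermediate
6 | Z-dibutylboron enolate of 5 | O=C1OC[C@H](Cc2ccccc2)N1/C(OB(CCCC)CCCC)=C/CC=C | intermediate
7 | dibutylboron aldolate of 8 | O=C1OC[C@H](Cc2ccccc2)N1C(=O)[C@@H](CC=C)[C@H](OB(CCCC)CCCC)c1ccc(O[Si](C)(C)C(C)(C)C)c(OC)c1 | intermediate
8 | (S)-4-benzyl-3-[(2S)-2-{(S)-hydroxy(Ar)methyl}pent-4-enoyl]oxazolidin-2-one | O=C1OC[C@H](Cc2ccccc2)N1C(=O)[C@@H](CC=C)[C@H](O)c1ccc(O[Si](C)(C)C(C)(C)C)c(OC)c1 | intermediate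
9 | (1S,2R)-1-Ar-2-allylpropane-1,3-diol | OC[C@@H](CC=C)[C@H](O)c1ccc(O[Si](C)(C)C(C)(C)C)c(OC)c1 | intermediate
10 | (2R)-2-[(S)-hydroxy(Ar)methyl]pent-4-en-1-yl acetate | CC(=O)OC[C@@H](CC=C)[C@H](O)c1ccc(O[Si](C)(C)C(C)(C)C)c(OC)c1 | intermediate
11 | (2R)-2-[(S)-hydroxy(Ar)methyl]-4,5-dihydroxypentyl acetate (both C4 epimers) | CC(=O)OC[C@@H](CC(O)CO)[C@H](O)c1ccc(O[Si](C)(C)C(C)(C)C)c(OC)c1 | intermediate
12 | (2R)-2-[(S)-hydroxy(Ar)methyl]-4-oxobutyl acetate | CC(=O)OC[C@@H](CC=O)[C@H](O)c1ccc(O[Si](C)(C)C(C)(C)C)c(OC)c1 | intermediate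
13 | [(2S,3R)-2-Ar-5-hydroxytetrahydrofuran-3-yl]methyl acetate (both anomers) | OC1C[C@H](COC(C)=O)[C@@H](c2ccc(O[Si](C)(C)C(C)(C)C)c(OC)c2)O1 | intermediate
14 | anomeric methanesulfonate of 13 | CS(=O)(=O)OC1C[C@H](COC(C)=O)[C@@H](c2ccc(O[Si](C)(C)C(C)(C)C)c(OC)c2)O1 | intermediate
15 | [(2S,3R)-2-Ar-2,3-dihydrofuran-3-yl]methyl acetate | C1=C[C@H](COC(C)=O)[C@@H](c2ccc(O[Si](C)(C)C(C)(C)C)c(OC)c2)O1 | intermediate
16 | N,N-dimethyliminium chloride of 17 | C[N+](C)=CC1=CO[C@H](c2ccc(O[Si](C)(C)C(C)(C)C)c(OC)c2)[C@H]1COC(C)=O.[Cl-] | intermediate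
17 | [(2S,3R)-2-Ar-4-formyl-2,3-dihydrofuran-3-yl]methyl acetate | O=CC1=CO[C@H](c2ccc(O[Si](C)(C)C(C)(C)C)c(OC)c2)[C@H]1COC(C)=O | intermediate
18 | 4-bromo-2-methoxyphenol | COc1cc(Br)ccc1O | starting material
19 | (4-bromo-2-methoxyphenoxy)(tert-butyl)dimethylsilane | COc1cc(Br)ccc1O[Si](C)(C)C(C)(C)C | intermediate
20 | 4-(TBSO)-3-methoxyphenylmagnesium bromide | COc1cc([Mg]Br)ccc1O[Si](C)(C)C(C)(C)C | intermediate
21 | [(2S,3R)-2-Ar-4-[hydroxy(Ar)methyl]-2,3-dihydrofuran-3-yl]methyl acetate (both carbinol epimers; bromomagnesium alkoxide until acid is added) | OC(c1ccc(O[Si](C)(C)C(C)(C)C)c(OC)c1)C1=CO[C@H](c2ccc(O[Si](C)(C)C(C)(C)C)c(OC)c2)[C@H]1COC(C)=O | intermediate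
22 | (R,E)-2-(acetoxymethyl)-1,4-di-Ar-3-formylbut-3-en-1-ylium | O=C/C(=C/c1ccc(O[Si](C)(C)C(C)(C)C)c(OC)c1)[C@H](COC(C)=O)[CH+]c1ccc(O[Si](C)(C)C(C)(C)C)c(OC)c1 | intermediate
23 | (3R,4S)-3-(acetoxymethyl)-4-Ar-6-(TBSO)-7-methoxy-3,4-dihydronaphthalene-2-carbaldehyde | COc1cc([C@H]2c3cc(O[Si](C)(C)C(C)(C)C)c(OC)cc3C=C(C=O)[C@@H]2COC(C)=O)ccc1O[Si](C)(C)C(C)(C)C | intermediate
24 | (3R,4S)-3-(acetoxymethyl)-6-hydroxy-4-(4-hydroxy-3-methoxyphenyl)-7-methoxy-3,4-dihydronaphthalene-2-carbaldehyde | COc1cc([C@H]2c3cc(O)c(OC)cc3C=C(C=O)[C@@H]2COC(C)=O)ccc1O | target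

**Count**

Total step count: 11. Longest linear sequence: 9 steps (1, 3, 4, 5, 6, 7, 8, 10, 11).

**Steps most likely to fail**

1. Step 10.
   - What may go wrong: the Grignard reagent may attack the acetate or add a second time to enal that forms early. The C4 cation may be diverted by trifluoroacetate capture, or by loss of acetic acid with aromatisation, before ring A reaches it. Facial selectivity in the closure may be poor.
   - Fallback (known chemistry, the two bonds made in separate operations): it sets out from lactol 13. Organocatalytic alpha-methylenation (aq. CH2O, pyrrolidine, propionic acid, i-PrOH, 45 °C) should give (2R)-2-[(S)-hydroxy(Ar)methyl]-3-formylbut-3-en-1-yl acetate F1.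
   - A Mizoroki–Heck reaction of this 2-substituted acrolein with 19 (Pd(OAc)2, P(o-tol)3, Et3N, MeCN, 80 °C) should give (2R,3E)-2-[(S)-hydroxy(Ar)methyl]-3-formyl-4-Ar-but-3-en-1-yl acetate F2.
   - A separate TFA treatment in CH2Cl2 at 0 °C closes ring B and comes back to the route at 23.

2. Step 8.
   - What may go wrong: the acid released may ionise the benzylic C–O bond of the enol ether. Acetic acid may be lost with aromatisation to a furan, and the arene may be formylated in competition.
   - Fallback: it sets out from 15. BF3·OEt2-catalysed addition of trimethyl orthoformate to the enol ether at –78 °C should give [(2S,3R)-2-Ar-4-(dimethoxymethyl)-5-methoxytetrahydrofuran-3-yl]methyl acetate F3.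
   - PPTS in wet acetone then unmasks the aldehyde and eliminates methanol, and the route is rejoined at 17.

3. Step 7.
   - What may go wrong: the acid-labile enol ether may hydrolyse or oligomerise during isolation, and substitution by chloride may occur at the anomeric center instead of elimination.
   - Fallback: it sets out from 13 and avoids the enol ether altogether. Heating with tert-butoxybis(dimethylamino)methane in toluene should aminomethylenate the open form 12 alpha to its formyl group, giving (2R,3E)-2-[(S)-hydroxy(Ar)methyl]-4-(dimethylamino)-3-formylbut-3-en-1-yl acetate F4.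
   - One equivalent of PPTS then closes the benzylic hydroxyl onto the vinylogous formamide carbon, and the route is rejoined at 17.

**Further compounds**

F1 | step 10 | (2R)-2-[(S)-hydroxy(Ar)methyl]-3-formylbut-3-en-1-yl acetate | O=CC(=C)[C@H](COC(C)=O)[C@H](O)c1ccc(O[Si](C)(C)C(C)(C)C)c(OC)c1
F2 | step 10 | (2R,3E)-2-[(S)-hydroxy(Ar)methyl]-3-formyl-4-Ar-but-3-en-1-yl acetate | O=C/C(=C/c1ccc(O[Si](C)(C)C(C)(C)C)c(OC)c1)[C@H](COC(C)=O)[C@H](O)c1ccc(O[Si](C)(C)C(C)(C)C)c(OC)c1
F3 | step 8 | [(2S,3R)-2-Ar-4-(dimethoxymethyl)-5-methoxytetrahydrofuran-3-yl]methyl acetate | COC1C(C(OC)OC)[C@H](COC(C)=O)[C@@H](c2ccc(O[Si](C)(C)C(C)(C)C)c(OC)c2)O1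
F4 | step 7 | (2R,3E)-2-[(S)-hydroxy(Ar)methyl]-4-(dimethylamino)-3-formylbut-3-en-1-yl acetate | CN(C)/C=C(/C=O)[C@H](COC(C)=O)[C@H](O)c1ccc(O[Si](C)(C)C(C)(C)C)c(OC)c1
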